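**Retrosynthetic overview**
- The target acid 19 comes from aldehyde 18 by Pinnick oxidation.
- Both rings of 18 are closed in one step by an intramolecular Diels–Alder reaction (C3a–C7a and C4–C5 bonds) of the linear keto-tetraenal 17, with the ketone already in the tether as in the presumed biosynthesis.
- 17 is not made directly. It is released in the flask from the conjugated enone acetal 15 by acetal hydrolysis and a prototropic double-bond shift, so C3 is set dynamically.
- 15 is built by linear chain extension (cross-metathesis, Wittig, HWE, oxidation) from homoallylic alcohol 8.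
- 8 comes from a catalytic asymmetric crotylboration of aldehyde 5, which is made from 2-ethylhex-2-enal and trimethyl orthoformate. This step sets C1, the only reagent-controlled stereocentre.

Assumption: locants C1–C7a are those of the target as a 1H-indene: C1 (CHMe), C2 (C=O), C3 (CHEt), C3a, C4 (C(Et)CO2H), C5 (C(Et)styryl), C6 (=CH), C7 (=CMe), C7a.
Assumption: 5, 7, 8, 10, 12, 14, 15 and 16 are carried as about 1:1 epimer mixtures at the CH(Et) carbon next to the acetal/formyl group (no descriptor written there); that centre is erased in step 8. 3 may be a 1E/1Z mixture.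

**Step 1**
Reactants: 1 (2E)-2-ethylhex-2-enal; 2 tert-butyldimethylsilyl trifluoromethanesulfonate
Product: 3 tert-butyl{[(1E,3E)-2-ethylhexa-1,3-dien-1-yl]oxy}dimethylsilane
Conditions: TBSOTf (1.2 equiv), Et3N (1.5 equiv), CH2Cl2, 0 °C → rt
Reagents that add atoms: TBSOTf (2), CC(C)(C)[Si](C)(C)OS(=O)(=O)C(F)(F)F
Why: Soft enolisation (O-silylation of the enal, then γ-deprotonation by Et3N) gives the 1-silyloxy-1,3-diene; no stereocentre is formed and the C1 geometry is irrelevant.

**Step 2**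
Reactants: 3 tert-butyl{[(1E,3E)-2-ethylhexa-1,3-dien-1-yl]oxy}dimethylsilane; 4 trimethyl orthoformate
Product: 5 (2E)-4-(dimethoxymethyl)-2-ethylhex-2-enal
Conditions: HC(OMe)3 (1.5 equiv), TMSOTf (5 mol %), CH2Cl2, −78 °C
Reagents that add atoms: trimethyl orthoformate (4), COC(OC)OC
Why: Vinylogous Mukaiyama (Mukaiyama–Ishida) reaction: the dimethoxycarbenium ion is attacked at the γ-carbon of the silyl dienol ether (α-attack would give a quaternary centre) and the (E)-enal is regenerated; the new CH(Et) centre is racemic and is erased in step 8.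

**Step 3**
Reactants: 5 (2E)-4-(dimethoxymethyl)-2-ethylhex-2-enal; 6 2-[(2E)-but-2-en-1-yl]-4,4,5,5-tetramethyl-1,3,2-dioxaborolane
Product: 8 (3S,4S,5E)-5,7-diethyl-8,8-dimethoxy-3-methylocta-1,5-dien-4-ol, via pinacol borate ester 7 (not isolated)
Conditions: 6 (1.3 equiv), (S)-TRIP (5 mol %), 4 Å MS, PhMe, −30 °C; aq. NaHCO3 work-up
Reagents that add atoms: (E)-crotylboronic acid pinacol ester (6), C/C=C/CB1OC(C)(C)C(C)(C)O1
Why: Chiral phosphoric acid-catalysed crotylboration through a closed chair transition state: the (E)-crotyl boronate gives the anti adduct and (S)-TRIP directs Si-face attack on the enal carbonyl, so the methyl-bearing carbon (future C1) is set as S, while the carbinol centre (S) is oxidised away in step 7.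

**Step 4**
Reactants: 8 (3S,4S,5E)-5,7-diethyl-8,8-dimethoxy-3-methylocta-1,5-dien-4-ol; 9 methacrolein
Product: 10 (2E,4S,5S,6E)-6,8-diethyl-5-hydroxy-9,9-dimethoxy-2,4-dimethylnona-2,6-dienal
Conditions: methacrolein (10 equiv), Hoveyda–Grubbs II (5 mol %), CH2Cl2, 40 °C
Reagents that add atoms: methacrolein (9), CC(=C)C=O
Why: Olefin cross-metathesis of the terminal alkene with excess methacrolein gives the (E)-2-methyl enal under thermodynamic control; the trisubstituted alkene is inert and no stereocentre is touched.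

**Step 5**
Reactants: 10 (2E,4S,5S,6E)-6,8-diethyl-5-hydroxy-9,9-dimethoxy-2,4-dimethylnona-2,6-dienal; 11 2-(triphenyl-λ5-phosphanylidene)butanal
Product: 12 (2E,4E,6S,7S,8E)-2,8,10-triethyl-7-hydroxy-11,11-dimethoxy-4,6-dimethylundeca-2,4,8-trienal
Conditions: 11 (1.5 equiv), PhMe, 90 °C
Reagents that add atoms: 2-(triphenylphosphoranylidene)butanal (11), CCC(C=O)=P(c1ccccc1)(c1ccccc1)c1ccccc1
Why: Wittig olefination with a formyl-stabilised ylide is E-selective (CHO trans to the chain) and stops after one homologation because the dienal product is less electrophilic; the free OH and the acetal are tolerated.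

**Step 6**
Reactants: 12 (2E,4E,6S,7S,8E)-2,8,10-triethyl-7-hydroxy-11,11-dimethoxy-4,6-dimethylundeca-2,4,8-trienal; 13 diethyl benzylphosphonate
Product: 14 (3E,5S,6S,7E,9E,11E)-2,4,10-triethyl-1,1-dimethoxy-6,8-dimethyl-12-phenyldodeca-3,7,9,11-tetraen-5-ol
Conditions: 13 (1.6 equiv), KOt-Bu (1.5 equiv), THF, 0 °C; then 12, 0 °C → rt
Reagents that add atoms: diethyl benzylphosphonate (13), CCOP(=O)(Cc1ccccc1)OCC
Why: Horner–Wadsworth–Emmons olefination with the benzylic phosphonate anion gives the (E)-styryl terminus, and the anion is too weak a base to deprotonate the secondary alcohol appreciably, which limits retro-aldol cleavage.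

**Step 7**
Reactants: 14 (3E,5S,6S,7E,9E,11E)-2,4,10-triethyl-1,1-dimethoxy-6,8-dimethyl-12-phenyldodeca-3,7,9,11-tetraen-5-ol
Product: 15 (3E,6S,7E,9E,11E)-2,4,10-triethyl-1,1-dimethoxy-6,8-dimethyl-12-phenyldodeca-3,7,9,11-tetraen-5-one
Conditions: Dess–Martin periodinane (1.3 equiv), NaHCO3 (5 equiv), CH2Cl2, 0 °C
Reagents that add atoms: none
Why: Dess–Martin oxidation of the secondary allylic alcohol under buffered, non-enolising conditions gives the conjugated enone without epimerising the adjacent CH(Me) centre (future C1) or moving the skipped triene.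

**Step 8**
Reactants: 15 (3E,6S,7E,9E,11E)-2,4,10-triethyl-1,1-dimethoxy-6,8-dimethyl-12-phenyldodeca-3,7,9,11-tetraen-5-one
Product: 18 (1S,3S,3aR,4R,5S,7aR)-3,4,5-triethyl-1,7-dimethyl-2-oxo-5-[(E)-2-phenylethenyl]-2,3,3a,4,5,7a-hexahydro-1H-indene-4-carbaldehyde, via enone aldehyde 16 (not isolated), via keto enal 17 (not isolated)
Conditions: PPTS (0.2 equiv), acetone/H2O 10:1, 40 °C; then PhMe (0.01 M), PhCO2H (10 mol %), BHT, 90 °C; then DBU (0.2 equiv), rt
Reagents that add atoms: water, O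
Why: Proposed new method: acetal hydrolysis exposes in 16 a C–H that is α to the aldehyde and γ to the enone, and its acid-catalysed prototropic shift through the common dienol (closest known: glutaconaldehyde-type tautomerism of 2-ene-1,5-dicarbonyls) gives the (E)-keto enal 17 as interconverting C3 epimers, of which only the 3S epimer reaches the CHO-endo, trans-fused intramolecular Diels–Alder transition state with both allylic C–H bonds (at C1 and C3) eclipsing the adjacent double bonds (A(1,3) control; closest known: thermal IMDA of 1,6,8-nonatrienes with a terminally activated dienophile), so the C1 centre fixes C7a, C3a, C4 and C5 in one step, C3 is set under Curtin–Hammett control, and the DBU finish equilibrates C1/C3 to the all-trans (thermodynamic) ketone.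

**Step 9**
Reactants: 18 (1S,3S,3aR,4R,5S,7aR)-3,4,5-triethyl-1,7-dimethyl-2-oxo-5-[(E)-2-phenylethenyl]-2,3,3a,4,5,7a-hexahydro-1H-indene-4-carbaldehyde
Product: 19 (1S,3S,3aR,4R,5S,7aR)-3,4,5-triethyl-1,7-dimethyl-2-oxo-5-[(E)-2-phenylethenyl]-2,3,3a,4,5,7a-hexahydro-1H-indene-4-carboxylic acid
Conditions: NaClO2, NaH2PO4, 2-methyl-2-butene, t-BuOH/H2O, 0 °C → rt
Reagents that add atoms: sodium chlorite, [Na+].[O-]Cl=O
Why: Pinnick oxidation converts the hindered, non-enolisable aldehyde into the acid, with 2-methyl-2-butene scavenging HOCl so that the ring alkene and the styrene survive; no stereocentre is touched.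

**Compound list**
1 | (2E)-2-ethylhex-2-enal | CCC/C=C(\CC)C=O | starting material
2 | tert-butyldimethylsilyl trifluoromethanesulfonate (TBSOTf) | CC(C)(C)[Si](C)(C)OS(=O)(=O)C(F)(F)F | starting material
3 | tert-butyl{[(1E,3E)-2-ethylhexa-1,3-dien-1-yl]oxy}dimethylsilane | CC/C=C/C(CC)=C/O[Si](C)(C)C(C)(C)C | intermediate
4 | trimethyl orthoformate | COC(OC)OC | starting material
5 | (2E)-4-(dimethoxymethyl)-2-ethylhex-2-enal (racemic at C4) | CCC(C(OC)OC)/C=C(\CC)C=O | intermediate
6 | 2-[(2E)-but-2-en-1-yl]-4,4,5,5-tetramethyl-1,3,2-dioxaborolane ((E)-crotylboronic acid pinacol ester) | C/C=C/CB1OC(C)(C)C(C)(C)O1 | starting material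
7 | 2-{[(3S,4S,5E)-5,7-diethyl-8,8-dimethoxy-3-methylocta-1,5-dien-4-yl]oxy}-4,4,5,5-tetramethyl-1,3,2-dioxaborolane | C=C[C@H](C)[C@H](OB1OC(C)(C)C(C)(C)O1)/C(CC)=C/C(CC)C(OC)OC | intermediate (not isolated)
8 | (3S,4S,5E)-5,7-diethyl-8,8-dimethoxy-3-methylocta-1,5-dien-4-ol | C=C[C@H](C)[C@H](O)/C(CC)=C/C(CC)C(OC)OC | intermediate
9 | methacrolein (2-methylprop-2-enal) | CC(=C)C=O | starting material
10 | (2E,4S,5S,6E)-6,8-diethyl-5-hydroxy-9,9-dimethoxy-2,4-dimethylnona-2,6-dienal | O=C/C(C)=C/[C@H](C)[C@H](O)/C(CC)=C/C(CC)C(OC)OC | intermediate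
11 | 2-(triphenyl-λ5-phosphanylidene)butanal | CCC(C=O)=P(c1ccccc1)(c1ccccc1)c1ccccc1 | starting material
12 | (2E,4E,6S,7S,8E)-2,8,10-triethyl-7-hydroxy-11,11-dimethoxy-4,6-dimethylundeca-2,4,8-trienal | O=C/C(CC)=C/C(C)=C/[C@H](C)[C@H](O)/C(CC)=C/C(CC)C(OC)OC | intermediate
13 | diethyl benzylphosphonate | CCOP(=O)(Cc1ccccc1)OCC | starting material
14 | (3E,5S,6S,7E,9E,11E)-2,4,10-triethyl-1,1-dimethoxy-6,8-dimethyl-12-phenyldodeca-3,7,9,11-tetraen-5-ol | c1ccccc1/C=C/C(CC)=C/C(C)=C/[C@H](C)[C@H](O)/C(CC)=C/C(CC)C(OC)OC | intermediate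
15 | (3E,6S,7E,9E,11E)-2,4,10-triethyl-1,1-dimethoxy-6,8-dimethyl-12-phenyldodeca-3,7,9,11-tetraen-5-one | c1ccccc1/C=C/C(CC)=C/C(C)=C/[C@H](C)C(=O)/C(CC)=C/C(CC)C(OC)OC | intermediate
16 | (3E,6S,7E,9E,11E)-2,4,10-triethyl-6,8-dimethyl-5-oxo-12-phenyldodeca-3,7,9,11-tetraenal (C2 epimers) | c1ccccc1/C=C/C(CC)=C/C(C)=C/[C@H](C)C(=O)/C(CC)=C/C(CC)C=O | intermediate (not isolated)
17 | (2E,4S,6S,7E,9E,11E)-2,4,10-triethyl-6,8-dimethyl-5-oxo-12-phenyldodeca-2,7,9,11-tetraenal (reactive epimer, equilibrating with 4R) | c1ccccc1/C=C/C(CC)=C/C(C)=C/[C@H](C)C(=O)[C@@H](CC)/C=C(\CC)C=O | intermediate (not isolated)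
18 | (1S,3S,3aR,4R,5S,7aR)-3,4,5-triethyl-1,7-dimethyl-2-oxo-5-[(E)-2-phenylethenyl]-2,3,3a,4,5,7a-hexahydro-1H-indene-4-carbaldehyde | CC[C@@H]1C(=O)[C@@H](C)[C@@H]2C(C)=C[C@@](/C=C/c3ccccc3)(CC)[C@](CC)(C=O)[C@H]21 | intermediate
19 | (1S,3S,3aR,4R,5S,7aR)-3,4,5-triethyl-1,7-dimethyl-2-oxo-5-[(E)-2-phenylethenyl]-2,3,3a,4,5,7a-hexahydro-1H-indene-4-carboxylic acid | CC[C@@H]1C(=O)[C@@H](C)[C@@H]2C(C)=C[C@@](/C=C/c3ccccc3)(CC)[C@](CC)(C(=O)O)[C@H]21 | target

**Totals**
Total step count: 9. Longest linear sequence: 9 steps (1 → 19).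

**Three steps most likely to fail, with fallbacks**

Step 8 (acetal unmasking, tautomerisation and cycloaddition). The dienol manifold could act as a sink, or enolisation at the CH(Me) centre could erode the ee before cyclisation. The fallback moves the cycloaddition to the alcohol oxidation level and sets out from 14. PPTS in wet acetone gives the non-conjugated hydroxy aldehyde F1. Catalytic DBU moves the double bond into conjugation to give the δ-hydroxy enal F2 as both C4 epimers. Heating in toluene at 100 °C converts the matched 4S epimer into the hydroxy cycloadduct F3; the unreactive epimer is recovered and re-equilibrated with DBU. Dess–Martin oxidation (NaHCO3) of F3 followed by DBU equilibration comes back to the route at 18.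

Step 3 (catalytic crotylboration, the only source of absolute configuration). The ee may be insufficient for this α-branched enal, or the acetal may interfere with the acid catalyst. The fallback sets the methyl centre by chirality transfer and sets out from 5. (R)-Pent-3-yn-2-ol with MsCl/Et3N gives (R)-pent-3-yn-2-yl methanesulfonate F4. With Pd(OAc)2/PPh3/Et2Zn in THF it forms an allenylzinc (anti-SN2′, then syn-SE2′, net inversion) that adds to 5 to give the anti homopropargylic alcohol F5. Pd-catalysed syn-hydrostannation (Bu3SnH, PdCl2(PPh3)2) puts tin on the methyl-bearing alkyne carbon to give the vinylstannane F6. Stille coupling of F6 with [(1E,3E)-3-ethyl-4-iodobuta-1,3-dien-1-yl]benzene F7 (from commercial (E)-but-1-en-3-yn-1-ylbenzene by ethylcupration with EtMgBr/CuBr·SMe2, then I2) comes back to the route at 14, bypassing steps 4–6.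

Step 6 (HWE on the unprotected hydroxy dienal). Retro-aldol cleavage under base or incomplete elimination could lower the yield. The fallback sets out from 12. Salt-free Ph3P=CH2 at −78 °C (which does not deprotonate the alcohol) gives the terminal tetraenol F8. Heck arylation of F8 with iodobenzene (Pd(OAc)2, Bu4NCl, Et3N, DMF, 50 °C) installs the (E)-styryl terminus and comes back to the route at 14.

**Further compounds**
F1 | step 8 | (3E,5S,6S,7E,9E,11E)-2,4,10-triethyl-5-hydroxy-6,8-dimethyl-12-phenyldodeca-3,7,9,11-tetraenal (C2 epimers) | c1ccccc1/C=C/C(CC)=C/C(C)=C/[C@H](C)[C@H](O)/C(CC)=C/C(CC)C=O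
F2 | step 8 | (2E,5S,6S,7E,9E,11E)-2,4,10-triethyl-5-hydroxy-6,8-dimethyl-12-phenyldodeca-2,7,9,11-tetraenal (C4 epimers) | c1ccccc1/C=C/C(CC)=C/C(C)=C/[C@H](C)[C@H](O)C(CC)/C=C(\CC)C=O
F3 | step 8 | (1S,2S,3S,3aR,4R,5S,7aR)-3,4,5-triethyl-2-hydroxy-1,7-dimethyl-5-[(E)-2-phenylethenyl]-2,3,3a,4,5,7a-hexahydro-1H-indene-4-carbaldehyde | CC[C@@H]1[C@@H](O)[C@@H](C)[C@@H]2C(C)=C[C@@](/C=C/c3ccccc3)(CC)[C@](CC)(C=O)[C@H]21
F4 | step 3 | (R)-pent-3-yn-2-yl methanesulfonate | CC#C[C@@H](C)OS(C)(=O)=O
F5 | step 3 | (4S,5S,6E)-6,8-diethyl-9,9-dimethoxy-4-methylnon-6-en-2-yn-5-ol | CC#C[C@H](C)[C@H](O)/C(CC)=C/C(CC)C(OC)OC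
F6 | step 3 | tributyl[(2E,4S,5S,6E)-6,8-diethyl-5-hydroxy-9,9-dimethoxy-4-methylnona-2,6-dien-2-yl]stannane | CCCC[Sn](CCCC)(CCCC)/C(C)=C/[C@H](C)[C@H](O)/C(CC)=C/C(CC)C(OC)OC
F7 | step 3 | [(1E,3E)-3-ethyl-4-iodobuta-1,3-dien-1-yl]benzene | I/C=C(CC)/C=C/c1ccccc1
F8 | step 6 | (3E,5S,6S,7E,9E)-2,4,10-triethyl-1,1-dimethoxy-6,8-dimethyldodeca-3,7,9,11-tetraen-5-ol | C=C/C(CC)=C/C(C)=C/[C@H](C)[C@H](O)/C(CC)=C/C(CC)C(OC)OC
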